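The numbers in the tables come from a simulation with made-up constants; the scatter is artificial.

Does the charge of solid reagent move the excess of left-handed product at 20 h?

| flask | left-handed substrate | right-handed substrate | solid reagent | free catalyst | remark | time |
|---|---|---|---|---|---|---|
| larch | 0.79 M | 0.79 M | 0.69 equiv | 1 mol% | run made earlier |  |
| birch | 0.79 M | 0.79 M | 3 equiv | 1 mol% | run made earlier |  |
| midnight | 0.79 M | 0.79 M | 0.600 equiv | 1 mol% |  | 20 h |
| spring | 0.79 M | 0.79 M | 0.800 equiv | 1 mol% |  | 20 h |
| dusk | 0.79 M | 0.79 M | 1.20 equiv | 1 mol% |  | 20 h |
| summer | 0.79 M | 0.79 M | 2.00 equiv | 1 mol% |  | 20 h |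

| run | time / h | left-handed product / % | right-handed product / % |
|---|---|---|---|
| larch | 0.500 | 0 | 0 |
| larch | 1.50 | 0.7 | 0.5 |
| larch | 3.00 | 1.1 | 0.4 |
| larch | 4.00 | 2.9 | 1.4 |
| larch | 6.00 | 4.6 | 0.9 |
| larch | 8.00 | 8.1 | 1.0 |
| larch | 10.0 | 11.2 | 0 |
| birch | 1.33 | 0 | 0 |
| birch | 3.00 | 1.3 | 0 |
| birch | 4.00 | 2.0 | 0.1 |
| birch | 6.00 | 4.6 | 1.0 |
| birch | 8.00 | 8.6 | 0 |
| birch | 10.0 | 10.8 | 0.5 |

(each reading ± 0.5 percentage points)

* excess of left-handed product over right-handed product at the end for midnight, spring, dusk, summer, in this order
* how that number moves from the first to the last of them (falls, then rises / hardly changes / rises, then falls / rises all the way / falls all the way)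

- free catalyst is single-handed; left-handed substrate and right-handed substrate are mirror images of each other, charged as a racemate, each of them at the stated concentration
- solid, in amounts per volume of the solution: solid reagent
- at the start none of the solid reagent is in solution
- an excess is the difference of the two amounts in percent of their sum
- "hardly changes" means that all values lie within two and a half points (for a concentration: within two and a half percent of the largest)

Larch and birch, at 0.69 equiv and 3 equiv, climb together within the scatter of 0.5 percentage points: at 10.0 h they read 11.2 % and 10.8 %. Summing their readings from 6.00 h on gives 0.0710; we call this ratio of right-handed product to left-handed product the leak. The excess is (1 − leak)/(1 + leak), here 86.7 %. That is a rough reading, because the right-handed readings behind it lie between 0 % and 1.0 %.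

Now the curve. From 4.00 h to 10.0 h left-handed product rises by 0.0143 h⁻¹ of the charge. Drawn back, the line meets zero at 2.28 h, the knee at the start. Drawn forward, it gives 25.2 % at 20 h, and with the leak 27.0 % for both products. For the ceiling we assume one unit of solid reagent per product. Equivalents count on left-handed substrate, which is half the charge, so midnight's 0.600 equiv stands for 30.0 %. The line reaches that level at 21.9 h, later than the end, and spring, dusk and summer charge more. Our reckoning is therefore one curve and one excess, 86.7 %.

The forecast gives 86 % for each flask and says hardly changes: “All four runs should therefore look alike”.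

The flasks give 89.9 %, 89.1 %, 89.0 % and 89.0 %: hardly changes.

    solid reagent ⇌ partner, rate k1*(cs1 - [partner]) while solid is left; crystals form when [partner] > cs1 (solubility = 0.640 M, k = 2.17 × 10⁻⁵ s⁻¹)
    free catalyst + left-handed substrate ⇌ catalyst intermediate A (K = 3.98 M⁻¹, k = 0.0888 M⁻¹ s⁻¹)
    partner + catalyst intermediate A → free catalyst + left-handed product (k = 0.00671 M⁻¹ s⁻¹)
    free catalyst + right-handed substrate ⇌ catalyst intermediate B (K = 0.469 M⁻¹, k = 0.184 M⁻¹ s⁻¹)
    partner + catalyst intermediate B → free catalyst + right-handed product (k = 0.00218 M⁻¹ s⁻¹)

In midnight, partner is made 1.72 times as fast as it is used up at 5.59 h, yet at 20.0 h solid reagent stands at 0 % and c(partner) at 0.0943 M, against 0.256 M in summer, which keeps 55.2 % of its solid. Left-handed product then stands at 22.8 % in midnight and 27.0 % in summer. The leak at that moment is 0.0534 in midnight, with an excess of 89.9 %, and 0.0581 in summer, with an excess of 89.0 %.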